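## Structural features

Isoplagilin (16) is an open-chain bis(bibenzyl) of four benzene rings: ring A (3-methoxyphenyl) is tied by a CH2CH2 chain to C1 of ring B, C5 of ring B is bonded directly to C1 of ring C, and C6 of ring C carries a second CH2CH2 chain ending in ring D (3-methoxyphenyl). Rings B and C are both catechols with hydroxyls at C3 and C4, so the C4 hydroxyl of ring B and the arm-bearing C6 of ring C flank the biaryl bond from opposite rings. There is no stereocenter, and the axis, with only one hydroxyl and one methylene in its ortho positions, is not a stable stereogenic element. The fragile groups are the two free catechols, which oxidise readily to ortho-quinones and bind metals; the two aryl methyl ethers must survive the unmasking, which favours benzyl ethers and hydrogenolysis. The real difficulty is regiochemical: four phenolic oxygens and two identical arms sit on an unsymmetrical biaryl, one arm meta to the axis (ring B) and the other ortho to it (ring C). The key step uses the fact that the oxygen on C4 of ring B and C6 of ring C are joined through five atoms (O–C4–C5–C1–C6), so one bridging carbon closes a six-membered lactone and is at the same time the first carbon of the ring-C arm.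

## Logic of the disconnections

16 back to 15. The three benzyl–oxygen bonds (on the oxygens at C3 of ring B and at C3 and C4 of ring C) and the two added hydrogens of the ring-C arm are removed in thought. This keeps both catechols masked to the last flask and lets one operation finish the arm and unmask everything. The forward step must saturate a stilbene and cleave three aryl benzyl ethers while leaving the two methyl ethers alone.

15 back to 11 and 13. The Cα=Cβ bond of the ring-C arm is cut. Cα stays on ring C at the aldehyde oxidation level, stored as the cyclic hemiacetal 11; Cβ and ring D arrive as the phosphonate carbanion 13, formed in the flask from 12. Ring D is removed and a compact tricyclic core remains. A phosphonate is chosen at this late stage because its carbanion is the stronger nucleophile toward a hindered ortho-aryl aldehyde and its phosphate by-product is removed by washing. The forward step needs 11 to open to 14 under base and the olefination to run beside a phenoxide.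

11 back to 10. No skeletal bond is cut; the hemiacetal carbon is raised to the lactone level, which is what the key step delivers. The forward demand is a hydride reduction that stops one stage short of the diol.

10 back to 8 and 9. Two bonds of the lactone are cut: C6(ring C)–C(=O) and C(=O)–O(C4 of ring B). This is the largest simplification: the ring vanishes, ring C becomes a plain 3,4-dioxygenated phenyl group, and the one-carbon unit is 9. The forward step must palladate C6 and not C2 of ring C, and the hydroxyl on C4 of ring B must be the only free one.

8 back to 4 and 6, by way of 7. The ring-B arm is treated like the ring-C arm: the two arm hydrogens are removed (7), then the Cα=Cβ bond is cut, giving 4 and the ylide 6, formed in the flask from 5. The ylide is used here because olefination of unprotected 4-hydroxybenzaldehydes with an excess of a benzylic ylide, which also serves as the base for the phenol, is established practice. The forward steps must reduce the alkene of 7 without hydrogenolysis of benzyl ethers, and the olefination must tolerate the phenoxide para to the formyl group of 4.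

4 back to 2 and 3. The biaryl bond C5(ring B)–C1(ring C) is cut. Cutting at the aldehyde stage places an electron-withdrawing group para to the phenoxide, which helps the cross-coupling. A bromide cross-coupling is preferred to direct ortho-arylation of the phenol with a pentavalent bismuth reagent, which would need two reagent-making steps and would transfer only one of its three aryl groups. The forward step is a coupling ortho to an unprotected hydroxyl.

2 back to 1. The C5–Br bond of ring B is cut; 1 already holds the mono-benzylated catechol and the formyl group. The forward step is a monobromination at the one open position ortho to the free hydroxyl.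

## Other disconnections considered

Alternative 1: The cut runs through the biaryl bond C5(ring B)–C1(ring C) and the C4(ring B)–O bond in one event.
- Forward key step: chloroarene A3 would be metalated between chlorine and the acetal oxygen and lose chloride to give the aryne of ring B. The ring-C arylmagnesium bromide A2, already carrying its arm, would add at C5, because the C3–O bond stabilises the carbanion developing at C4. That carbanion would be borylated and oxidised to the phenol A1, and acid would then release 16.
- In favour: both arms are in place before the union, one polar effect controls both new bonds, and no transition metal is needed. Only one step follows the key event, against three after step 5; on end-game and on longest linear sequence this plan is the better one. Ring C needs no site selection because the halogen of the A2 precursor fixes the position, which is at least equal to the chosen plan.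
- Against: each fragment is a halogenated bibenzyl, so each needs its own olefination and diimide reduction (hydrogenation over palladium would attack the halides). The key event chains three reactions on hindered partners: a 2-substituted aryl Grignard must meet a short-lived aryne made with strong base beside benzylic CH2 groups, and the resulting carbanion, flanked by an acetal and the new aryl group, must be borylated faster than it is protonated.
- Comparison: structurally both plans pivot on C4 of ring B, but here the C4–O bond is made, while the chosen plan uses an oxygen already present as director and tether end. Mechanistically it is polar aryne addition against carboxylate-assisted palladation, with more separate ways to fail in one flask. The total step count is expected to be equal or somewhat higher.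

Alternative 2: The cut removes both arm double bonds at once.
- Forward key step: dialdehyde A5 would react with two equivalents of the carbanion 13 (the reagent of step 7, made from 12) to give the E,E-bis-stilbene A4; one hydrogenation would then saturate both alkenes and cleave four benzyl ethers to give 16.
- In favour: it uses the identity of the two arms, so one operation installs rings A and D, where the chosen plan runs two olefinations (steps 3 and 7) with two different phosphorus reagents. Neither aldehyde is deactivated by a phenoxide, and the phosphate by-product is water-soluble; on olefination reliability this plan is better than step 3 and equal to step 7. The final hydrogenation equals step 8, and no separate diimide step is needed.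
- Against: the burden moves to A5. Its biaryl bond would have to be formed intramolecularly across a temporary ester tether, the tether carbonyl reduced, both termini brought to the aldehyde level, and the oxygen freed from the tether benzylated. These redox and protecting-group steps add nothing to the skeleton.
- Comparison: structurally both plans pass through a lactone between the C4 oxygen of ring B and C6 of ring C. The chosen plan makes it from 9 after the biaryl bond exists and needs no fourth benzyl group. Mechanistically it is carbanion olefination against C–H carbonylation, and the olefination is the more predictable step. The route to A5 is expected to make the overall count equal or longer.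

Alternative 3: The cut goes through ring B itself, at C1–C2 and C4–C5.
- Forward key step: keto ester A7 would add through its C2 to the β-carbon of enone A8 (Michael addition). Its C4, the benzyloxy-bearing methylene, would then condense on the aryl ketone to give cyclohexenone A6 as the racemic trans isomer, the ester-bearing carbon being epimerisable. Decarboxylation, dehydrogenative aromatisation and hydrogenolysis would follow.
- In favour: the substitution pattern of ring B is fixed by connectivity, with no aromatic substitution or C–H site selection, and on this point it is better than the chosen plan. The biaryl bond is never made by coupling, the reagents are cheap, and no carbon monoxide is used. The two stereocenters are erased later, so on stereochemistry the plans are equal.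
- Against: the condensation must use the less acidic alkoxy-bearing carbon against a hindered ortho-substituted aryl ketone, in competition with γ-deprotonation of the β-alkyl enone and retro-Michael cleavage. The later aromatisation of a 2-alkoxycyclohexenone beside several benzylic CH2 groups and electron-rich rings is the weak point. A8 itself needs a multistep ring-C ketone.
- Comparison: structurally it builds a ring the chosen plan buys. Mechanistically it relies on enolate chemistry and a late oxidation, against a redox-neutral substrate and one catalytic oxidation. Three steps follow the key step, equal to the chosen plan, but the way to A8 should make the whole longer.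

Key step: step 5

Remark on the chemistry: 3,4-bis(benzyloxy)phenylboronic acid (3) is taken as a stock boronic acid; 7 is expected as an E/Z mixture and 15 mainly as the E isomer, which is immaterial because both alkenes are saturated afterwards.

## Route

Step 1
Reactants: 1 3-(benzyloxy)-4-hydroxybenzaldehyde
Product: 2 3-(benzyloxy)-5-bromo-4-hydroxybenzaldehyde
Conditions: Br2 (1.05 equiv), NaOAc (1.5 equiv), AcOH, 15–20 °C
Reagents that add atoms: bromine, BrBr
Why: Electrophilic aromatic bromination; the free hydroxyl is the strongest director and C5 is its only open ortho or para position, as in the bromination of vanillin. Acetate buffers the HBr so the benzyl ether is not cleaved.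

Step 2
Reactants: 2 3-(benzyloxy)-5-bromo-4-hydroxybenzaldehyde; 3 3,4-bis(benzyloxy)phenylboronic acid
Product: 4 3-(benzyloxy)-5-[3,4-bis(benzyloxy)phenyl]-4-hydroxybenzaldehyde
Conditions: Pd(dppf)Cl2 (3 mol%), K2CO3 (3 equiv), 1,4-dioxane/H2O (4:1), 85 °C
Reagents that add atoms: none
Why: Suzuki–Miyaura cross-coupling; zerovalent palladium inserts into the C5–Br bond, which the para-formyl group keeps reactive although the ring is a phenoxide, and transmetalation and reductive elimination form the C5(ring B)–C1(ring C) bond. Bromophenol aldehydes of the 5-bromovanillin type are established partners.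

Step 3
Reactants: 4 3-(benzyloxy)-5-[3,4-bis(benzyloxy)phenyl]-4-hydroxybenzaldehyde; 5 (3-methoxybenzyl)triphenylphosphonium chloride
Product: 7 2-(benzyloxy)-6-[3,4-bis(benzyloxy)phenyl]-4-[2-(3-methoxyphenyl)ethenyl]phenol (E/Z mixture), via (3-methoxybenzylidene)triphenylphosphorane 6 (not isolated)
Conditions: 5 (2.6 equiv), n-BuLi (2.5 equiv), THF, 0 °C; then 4, 0 °C to 50 °C
Reagents that add atoms: none
Why: Wittig olefination with a semi-stabilised ylide; the first equivalent of 6 is spent on the phenol and the lithium phenoxide aldehyde reacts with the excess. No geometric control is needed because step 4 removes the alkene.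

Step 4
Reactants: 7 2-(benzyloxy)-6-[3,4-bis(benzyloxy)phenyl]-4-[2-(3-methoxyphenyl)ethenyl]phenol (E/Z mixture)
Product: 8 2-(benzyloxy)-6-[3,4-bis(benzyloxy)phenyl]-4-[2-(3-methoxyphenyl)ethyl]phenol
Conditions: TsNHNH2 (6 equiv), NaOAc (8 equiv), THF/H2O (1:1), reflux
Reagents that add atoms: none
Why: Diimide reduction; HN=NH released from the sulfonyl hydrazide transfers two hydrogens to the stilbene in a concerted syn fashion. The three benzyl ethers, which catalytic hydrogenation over palladium would cleave, are untouched.

Step 5
Reactants: 8 2-(benzyloxy)-6-[3,4-bis(benzyloxy)phenyl]-4-[2-(3-methoxyphenyl)ethyl]phenol; 9 carbon monoxide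
Product: 10 4,8,9-tris(benzyloxy)-2-[2-(3-methoxyphenyl)ethyl]-6H-benzo[c]chromen-6-one
Conditions: Pd(OAc)2 (10 mol%), Cu(OAc)2 (2.2 equiv), 9 (1 atm, balloon), mesitylene, 120 °C
Reagents that add atoms: none
Why: Hydroxyl-directed C–H carbonylation of a 2-arylphenol, a known way to benzo[c]chromen-6-ones under divalent palladium. The phenol of 8 replaces acetate on Pd(OAc)2, and acetate-assisted concerted metalation–deprotonation at C6 of ring C gives a six-membered oxapalladacycle. Insertion of 9 into the Pd–aryl bond gives a seven-membered acyl palladacycle, and acyl–oxygen reductive elimination closes the six-membered lactone (formally a 6-exo-trig attack of the phenoxide oxygen on the acyl carbon) and leaves zerovalent palladium, which two equivalents of Cu(OAc)2 bring back to the divalent state. Two skeletal bonds result, C6(ring C)–C(=O) and C(=O)–O(C4 of ring B). No stereocenter is created. The selectivity required is C6 over C2 of ring C: C2 sits in the pocket between the axis and the C3 benzyloxy group, whereas C6 has a hydrogen neighbour and lies para to that ether, so steric and electronic bias point the same way. Chemoselectivity rests on 8 having one free hydroxyl: benzyl ethers cannot bind as anionic ligands, rings A and D carry no director, and every ortho and para position of the phenol ring is substituted, which also suppresses oxidative phenol coupling by Cu(OAc)2.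

Step 6
Reactants: 10 4,8,9-tris(benzyloxy)-2-[2-(3-methoxyphenyl)ethyl]-6H-benzo[c]chromen-6-one
Product: 11 4,8,9-tris(benzyloxy)-2-[2-(3-methoxyphenyl)ethyl]-6H-benzo[c]chromen-6-ol (racemic)
Conditions: i-Bu2AlH (1.2 equiv), CH2Cl2, −78 °C; aq. potassium sodium tartrate
Reagents that add atoms: none
Why: Partial reduction of a lactone to a lactol; the aluminium hemiacetal is held in the six-membered ring at −78 °C and released only on work-up. The hemiacetal carbon forms without control (racemic), which is irrelevant because step 7 destroys it.

Step 7
Reactants: 11 4,8,9-tris(benzyloxy)-2-[2-(3-methoxyphenyl)ethyl]-6H-benzo[c]chromen-6-ol (racemic); 12 diethyl (3-methoxybenzyl)phosphonate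
Product: 15 2-(benzyloxy)-6-{4,5-bis(benzyloxy)-2-[(E)-2-(3-methoxyphenyl)ethenyl]phenyl}-4-[2-(3-methoxyphenyl)ethyl]phenol, via potassium phosphonate carbanion 13 (not isolated), via ring-opened hydroxy aldehyde 14 (not isolated)
Conditions: 12 (2.2 equiv), KOt-Bu (3.4 equiv), THF, 0 °C; then 11, 0 °C to 40 °C; aq. NH4Cl
Reagents that add atoms: none
Why: Horner–Wadsworth–Emmons olefination of a lactol; one equivalent of KOt-Bu deprotonates 11, whose alkoxide opens to the phenoxide aldehyde 14, and the carbanion 13 adds to it, the potassium β-oxido phosphonate collapsing to the E-stilbene and water-soluble diethyl phosphate. The formyl group of 14 sits on ring C and is only weakly conjugated with the ring-B phenoxide through the twisted biaryl, so it keeps its electrophilicity. Geometry is irrelevant because step 8 saturates the alkene.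

Step 8
Reactants: 15 2-(benzyloxy)-6-{4,5-bis(benzyloxy)-2-[(E)-2-(3-methoxyphenyl)ethenyl]phenyl}-4-[2-(3-methoxyphenyl)ethyl]phenol
Product: 16 isoplagilin (3-{4,5-dihydroxy-2-[2-(3-methoxyphenyl)ethyl]phenyl}-5-[2-(3-methoxyphenyl)ethyl]benzene-1,2-diol)
Conditions: H2 (1 atm), 10% Pd/C, EtOAc/MeOH (1:1), rt; work-up under argon
Reagents that add atoms: none
Why: Heterogeneous hydrogenation and hydrogenolysis in one operation; the stilbene is saturated and the three aryl benzyl ethers are cleaved. Aryl methyl ethers and the diarylethane chains are inert, and the catechols appear only in this last step.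

## Compound list

1 | 3-(benzyloxy)-4-hydroxybenzaldehyde | O=Cc1ccc(O)c(OCc2ccccc2)c1 | starting material
2 | 3-(benzyloxy)-5-bromo-4-hydroxybenzaldehyde | O=Cc1cc(Br)c(O)c(OCc2ccccc2)c1 | intermediate
3 | 3,4-bis(benzyloxy)phenylboronic acid | OB(O)c1ccc(OCc2ccccc2)c(OCc2ccccc2)c1 | starting material
4 | 3-(benzyloxy)-5-[3,4-bis(benzyloxy)phenyl]-4-hydroxybenzaldehyde | O=Cc1cc(OCc2ccccc2)c(O)c(-c2ccc(OCc3ccccc3)c(OCc3ccccc3)c2)c1 | intermediate
5 | (3-methoxybenzyl)triphenylphosphonium chloride | COc1cccc(C[P+](c2ccccc2)(c2ccccc2)c2ccccc2)c1.[Cl-] | starting material
6 | (3-methoxybenzylidene)triphenylphosphorane (ylide, not isolated) | COc1cccc(C=P(c2ccccc2)(c2ccccc2)c2ccccc2)c1 | intermediate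
7 | 2-(benzyloxy)-6-[3,4-bis(benzyloxy)phenyl]-4-[2-(3-methoxyphenyl)ethenyl]phenol, E/Z mixture | COc1cccc(C=Cc2cc(OCc3ccccc3)c(O)c(-c3ccc(OCc4ccccc4)c(OCc4ccccc4)c3)c2)c1 | intermediate
8 | 2-(benzyloxy)-6-[3,4-bis(benzyloxy)phenyl]-4-[2-(3-methoxyphenyl)ethyl]phenol | COc1cccc(CCc2cc(OCc3ccccc3)c(O)c(-c3ccc(OCc4ccccc4)c(OCc4ccccc4)c3)c2)c1 | intermediate
9 | carbon monoxide | [C-]#[O+] | starting material
10 | 4,8,9-tris(benzyloxy)-2-[2-(3-methoxyphenyl)ethyl]-6H-benzo[c]chromen-6-one | COc1cccc(CCc2cc(OCc3ccccc3)c3OC(=O)c4cc(OCc5ccccc5)c(OCc5ccccc5)cc4-c3c2)c1 | intermediate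
11 | 4,8,9-tris(benzyloxy)-2-[2-(3-methoxyphenyl)ethyl]-6H-benzo[c]chromen-6-ol, racemic | COc1cccc(CCc2cc(OCc3ccccc3)c3OC(O)c4cc(OCc5ccccc5)c(OCc5ccccc5)cc4-c3c2)c1 | intermediate
12 | diethyl (3-methoxybenzyl)phosphonate | CCOP(=O)(Cc1cccc(OC)c1)OCC | starting material
13 | potassium (diethoxyphosphoryl)(3-methoxyphenyl)methanide (phosphonate carbanion, not isolated) | CCOP(=O)(OCC)[CH-]c1cccc(OC)c1.[K+] | intermediate
14 | 4,5-bis(benzyloxy)-2-{3-(benzyloxy)-2-hydroxy-5-[2-(3-methoxyphenyl)ethyl]phenyl}benzaldehyde (open form of 11, not isolated) | COc1cccc(CCc2cc(OCc3ccccc3)c(O)c(-c3cc(OCc4ccccc4)c(OCc4ccccc4)cc3C=O)c2)c1 | intermediate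
15 | 2-(benzyloxy)-6-{4,5-bis(benzyloxy)-2-[(E)-2-(3-methoxyphenyl)ethenyl]phenyl}-4-[2-(3-methoxyphenyl)ethyl]phenol | COc1cccc(CCc2cc(OCc3ccccc3)c(O)c(-c3cc(OCc4ccccc4)c(OCc4ccccc4)cc3/C=C/c3cccc(OC)c3)c2)c1 | intermediate
16 | isoplagilin, 3-{4,5-dihydroxy-2-[2-(3-methoxyphenyl)ethyl]phenyl}-5-[2-(3-methoxyphenyl)ethyl]benzene-1,2-diol | COc1cccc(CCc2cc(O)c(O)c(-c3cc(O)c(O)cc3CCc3cccc(OC)c3)c2)c1 | target

## Step count and risks

Total step count: 8. Longest linear sequence: 8 steps (1 → 2 → 4 → 7 → 8 → 10 → 11 → 15 → 16); 3, 5, 9 and 12 are bought.

Least certain steps:

Step 5 (key step). Most likely failures: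
- reduction of the catalyst by carbon monoxide to inactive zerovalent palladium aggregates faster than Cu(OAc)2 can reoxidise it;
- oxidative degradation of the electron-rich phenol at 120 °C;
- C–O reductive elimination before uptake of 9, contracting the ring to a dibenzofuran;
- partial palladation at C2 of ring C.

Fallback, from 4 back to 10: the C–H activation is replaced by a C–Br bond placed before the arm is built. N-Bromosuccinimide (MeCN, 0 °C) should brominate 4 on ring C, the only ring not deactivated by the formyl group, para to the C3 ether, giving 3-(benzyloxy)-5-[4,5-bis(benzyloxy)-2-bromophenyl]-4-hydroxybenzaldehyde F1. Olefination with 6 as in step 3 gives 2-(benzyloxy)-6-[4,5-bis(benzyloxy)-2-bromophenyl]-4-[2-(3-methoxyphenyl)ethenyl]phenol F2, and diimide reduction as in step 4 gives 2-(benzyloxy)-6-[4,5-bis(benzyloxy)-2-bromophenyl]-4-[2-(3-methoxyphenyl)ethyl]phenol F3. Carbonylative lactonisation (Pd(OAc)2, Xantphos, Et3N, CO 1 atm, toluene, 100 °C) then proceeds by oxidative addition of zerovalent palladium into C–Br, CO insertion and capture of the acyl group by the neighbouring phenol, returning to 10. This is standard alkoxycarbonylation of an aryl bromide.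

Step 3. The phenoxide para to the formyl group lowers its electrophilicity, so olefination may stall while the ylide slowly decomposes.

Fallback, from 4 back to 8: (3-methoxybenzyl)magnesium chloride (2.5 equiv, THF, 0 °C) adds to the aldehyde even as its phenoxide and gives racemic 2-(benzyloxy)-6-[3,4-bis(benzyloxy)phenyl]-4-[1-hydroxy-2-(3-methoxyphenyl)ethyl]phenol F4. Ionic deoxygenation (Et3SiH, CF3CO2H, CH2Cl2, 0 °C) through the cation stabilised by the para hydroxyl delivers 8 directly, bypassing 7 and step 4.

Step 6. Over-reduction is the risk: collapse of the aluminium hemiacetal with loss of the phenoxide exposes an aldehyde to a second hydride.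

Fallback, from 10 back to 11: MeNH(OMe)·HCl and AlMe3 (CH2Cl2, 0 °C to rt) open the lactone to 4,5-bis(benzyloxy)-2-{3-(benzyloxy)-2-hydroxy-5-[2-(3-methoxyphenyl)ethyl]phenyl}-N-methoxy-N-methylbenzamide F5. LiAlH4 (THF, −20 °C) gives a chelated tetrahedral intermediate that resists further reduction; on work-up the aldehyde 14 closes to 11.

Step 7. The ring–chain equilibrium may hold the substrate as the closed lactol alkoxide, and the open aldehyde is hindered by the ortho aryl group and electron-rich, so addition of 13 may be slow. The potassium β-oxido phosphonate, whose carbanion carbon is stabilised only by an aryl group, may also be slow to eliminate.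

Fallback, from 11 to 16: (3-methoxybenzyl)magnesium chloride (3 equiv, THF, 0 °C to rt) adds to the open form to give racemic 2-(benzyloxy)-6-{4,5-bis(benzyloxy)-2-[1-hydroxy-2-(3-methoxyphenyl)ethyl]phenyl}-4-[2-(3-methoxyphenyl)ethyl]phenol F6. Hydrogenation over Pd/C in EtOAc/AcOH with a trace of HClO4 hydrogenolyses the electron-rich secondary benzylic C–O bond together with the three benzyl ethers and gives 16 directly, bypassing 15. Capture of the benzylic cation by the neighbouring phenol would only create another benzylic C–O bond cleaved under the same conditions.

## Further compounds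

F1 | step 5 | 3-(benzyloxy)-5-[4,5-bis(benzyloxy)-2-bromophenyl]-4-hydroxybenzaldehyde | O=Cc1cc(OCc2ccccc2)c(O)c(-c2cc(OCc3ccccc3)c(OCc3ccccc3)cc2Br)c1
F2 | step 5 | 2-(benzyloxy)-6-[4,5-bis(benzyloxy)-2-bromophenyl]-4-[2-(3-methoxyphenyl)ethenyl]phenol, E/Z mixture | COc1cccc(C=Cc2cc(OCc3ccccc3)c(O)c(-c3cc(OCc4ccccc4)c(OCc4ccccc4)cc3Br)c2)c1
F3 | step 5 | 2-(benzyloxy)-6-[4,5-bis(benzyloxy)-2-bromophenyl]-4-[2-(3-methoxyphenyl)ethyl]phenol | COc1cccc(CCc2cc(OCc3ccccc3)c(O)c(-c3cc(OCc4ccccc4)c(OCc4ccccc4)cc3Br)c2)c1
F4 | step 3 | 2-(benzyloxy)-6-[3,4-bis(benzyloxy)phenyl]-4-[1-hydroxy-2-(3-methoxyphenyl)ethyl]phenol, racemic | COc1cccc(CC(O)c2cc(OCc3ccccc3)c(O)c(-c3ccc(OCc4ccccc4)c(OCc4ccccc4)c3)c2)c1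
F5 | step 6 | 4,5-bis(benzyloxy)-2-{3-(benzyloxy)-2-hydroxy-5-[2-(3-methoxyphenyl)ethyl]phenyl}-N-methoxy-N-methylbenzamide | COc1cccc(CCc2cc(OCc3ccccc3)c(O)c(-c3cc(OCc4ccccc4)c(OCc4ccccc4)cc3C(=O)N(C)OC)c2)c1
F6 | step 7 | 2-(benzyloxy)-6-{4,5-bis(benzyloxy)-2-[1-hydroxy-2-(3-methoxyphenyl)ethyl]phenyl}-4-[2-(3-methoxyphenyl)ethyl]phenol, racemic | COc1cccc(CCc2cc(OCc3ccccc3)c(O)c(-c3cc(OCc4ccccc4)c(OCc4ccccc4)cc3C(O)Cc3cccc(OC)c3)c2)c1
A1 | alternative 1 | 2-{4,5-bis(methoxymethoxy)-2-[2-(3-methoxyphenyl)ethyl]phenyl}-6-(methoxymethoxy)-4-[2-(3-methoxyphenyl)ethyl]phenol | COc1cccc(CCc2cc(OCOC)c(O)c(-c3cc(OCOC)c(OCOC)cc3CCc3cccc(OC)c3)c2)c1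
A2 | alternative 1 | {4,5-bis(methoxymethoxy)-2-[2-(3-methoxyphenyl)ethyl]phenyl}magnesium bromide | COCOc1cc(CCc2cccc(OC)c2)c([Mg]Br)cc1OCOC
A3 | alternative 1 | 1-chloro-3-(methoxymethoxy)-5-[2-(3-methoxyphenyl)ethyl]benzene | COCOc1cc(Cl)cc(CCc2cccc(OC)c2)c1
A4 | alternative 2 | 1,2-bis(benzyloxy)-3-{4,5-bis(benzyloxy)-2-[(E)-2-(3-methoxyphenyl)ethenyl]phenyl}-5-[(E)-2-(3-methoxyphenyl)ethenyl]benzene | COc1cccc(/C=C/c2cc(OCc3ccccc3)c(OCc3ccccc3)c(-c3cc(OCc4ccccc4)c(OCc4ccccc4)cc3/C=C/c3cccc(OC)c3)c2)c1
A5 | alternative 2 | 2,3,4',5'-tetrakis(benzyloxy)biphenyl-2',5-dicarbaldehyde | O=Cc1cc(OCc2ccccc2)c(OCc2ccccc2)c(-c2cc(OCc3ccccc3)c(OCc3ccccc3)cc2C=O)c1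
A6 | alternative 3 | racemic trans ethyl 3-(benzyloxy)-4-{4,5-bis(benzyloxy)-2-[2-(3-methoxyphenyl)ethyl]phenyl}-6-[2-(3-methoxyphenyl)ethyl]-2-oxocyclohex-3-ene-1-carboxylate | CCOC(=O)[C@H]1[C@H](CCc2cccc(OC)c2)CC(c2cc(OCc3ccccc3)c(OCc3ccccc3)cc2CCc2cccc(OC)c2)=C(OCc2ccccc2)C1=O
A7 | alternative 3 | ethyl 4-(benzyloxy)-3-oxobutanoate | CCOC(=O)CC(=O)COCc1ccccc1
A8 | alternative 3 | (E)-1-{4,5-bis(benzyloxy)-2-[2-(3-methoxyphenyl)ethyl]phenyl}-5-(3-methoxyphenyl)pent-2-en-1-one | COc1cccc(CC/C=C/C(=O)c2cc(OCc3ccccc3)c(OCc3ccccc3)cc2CCc2cccc(OC)c2)c1
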